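**Plan**

- Retrosynthesis: the two aryl–prenyl bonds, C6–C1'' on ring A and C5'–C1''' on ring B, are cut first, which returns both prenyl groups to oxygen as 1,1-dimethylallyl ethers on O5 and O4' of an (S)-flavanone. O1–C2 and C2–C3 of ring C are cut next, giving a ring A acetophenone and a ring B benzaldehyde.
- Enabling feature: each prenyl carbon lies ortho to a phenolic oxygen. On ring A, C6 is the only open ortho position of O5 because C4a is the ring-fusion carbon. On ring B, C5' is ortho to O4' and para to O2'.
- Forward: the ketone and the aldehyde, each already carrying its tertiary allyl ether and one TIPS ether, are joined by an aldol addition (C2–C3). Ring C is closed by Mitsunobu etherification (O1–C2). A twofold Claisen rearrangement then forms both prenyl bonds without closing a ring, and desilylation ends the route.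
- Stereochemistry: C2 is the only stereocentre. It is formed racemic, and the S enantiomer is secured by a catalyst-controlled kinetic resolution (asymmetric transfer hydrogenation) before the rearrangement. It is then carried through a neutral thermal step and a buffered fluoride step.

Key step: step 9

Assumption: the (R,R)-configured transfer-hydrogenation catalyst is taken to reduce the (2R)-flavanone faster, as is usual for such catalysts with aryl ketones; if the sense were reversed on this substrate, the (S,S) catalyst would be used in step 8.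

Flavanone numbering is used throughout: unprimed locants for rings A and C (2-arylchroman-4-one), primed locants for ring B.

**Step 1**
Reactants: 1 2-methylbut-3-en-2-ol
Product: 3 tert-butyl 2-methylbut-3-en-2-yl carbonate, via lithium 2-methylbut-3-en-2-olate 2 (not isolated)
Conditions: n-BuLi, THF, −78 °C; then Boc2O, −78 °C → rt
Reagents that add atoms: di-tert-butyl dicarbonate (Boc2O), CC(C)(C)OC(=O)OC(=O)OC(C)(C)C
Why: O-acylation of a preformed tertiary lithium alkoxide with Boc2O is the standard way to a mixed tert-butyl allylic carbonate and avoids the symmetrical carbonate.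

**Step 2**
Reactants: 4 2,4,6-trihydroxyacetophenone (dried)
Product: 5 1-[2,6-dihydroxy-4-(triisopropylsilyloxy)phenyl]ethan-1-one
Conditions: TIPSCl (1.05 equiv), imidazole, DMF, 0 °C
Reagents that add atoms: triisopropylsilyl chloride (TIPSCl), CC(C)[Si](Cl)(C(C)C)C(C)C
Why: Phenol silylation should be selective for the para hydroxyl, which is the most acidic and the only one not hydrogen-bonded to the acetyl group, while the bulky silyl chloride avoids the two chelated ortho hydroxyls.

**Step 3**
Reactants: 5 1-[2,6-dihydroxy-4-(triisopropylsilyloxy)phenyl]ethan-1-one; 3 tert-butyl 2-methylbut-3-en-2-yl carbonate (1.2 equiv)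
Product: 6 1-[2-hydroxy-6-(2-methylbut-3-en-2-yloxy)-4-(triisopropylsilyloxy)phenyl]ethan-1-one
Conditions: Pd(PPh3)4 (5 mol%), THF, 0 °C → rt; concentration below 30 °C
Reagents that add atoms: none
Why: In this decarboxylative allylic etherification (Tsuji–Trost type), zerovalent palladium ionises the carbonate, the released tert-butoxide deprotonates one of the two equivalent ortho phenols, and the phenoxide attacks the more substituted allyl terminus at low temperature to give the tertiary ether; the remaining hydroxyl is then strongly chelated and hindered, so mono-etherification is expected.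

**Step 4**
Reactants: 7 2,4-dihydroxybenzaldehyde; 3 tert-butyl 2-methylbut-3-en-2-yl carbonate (1.1 equiv)
Product: 8 2-hydroxy-4-(2-methylbut-3-en-2-yloxy)benzaldehyde
Conditions: Pd(PPh3)4 (5 mol%), THF, 0 °C
Reagents that add atoms: none
Why: The same decarboxylative allylic etherification should take place at the 4-hydroxyl only, since it is the more acidic phenol and is not chelated to the formyl group.

**Step 5**
Reactants: 8 2-hydroxy-4-(2-methylbut-3-en-2-yloxy)benzaldehyde
Product: 9 4-(2-methylbut-3-en-2-yloxy)-2-(triisopropylsilyloxy)benzaldehyde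
Conditions: TIPSCl, imidazole, DMAP (cat.), DMF, rt
Reagents that add atoms: triisopropylsilyl chloride (TIPSCl), CC(C)[Si](Cl)(C(C)C)C(C)C
Why: Silylation of the remaining chelated phenol under neutral conditions is routine for salicylaldehydes and installs the bulky group that later shields C3'.

**Step 6**
Reactants: 6 1-[2-hydroxy-6-(2-methylbut-3-en-2-yloxy)-4-(triisopropylsilyloxy)phenyl]ethan-1-one; 9 4-(2-methylbut-3-en-2-yloxy)-2-(triisopropylsilyloxy)benzaldehyde
Product: 11 rac-3-hydroxy-1-[2-hydroxy-6-(2-methylbut-3-en-2-yloxy)-4-(triisopropylsilyloxy)phenyl]-3-[4-(2-methylbut-3-en-2-yloxy)-2-(triisopropylsilyloxy)phenyl]propan-1-one, via dilithium enolate phenoxide 10 (not isolated)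
Conditions: LiN(iPr)2 (2.1 equiv), THF, −78 °C; then 9, −78 °C; AcOH quench at −78 °C
Reagents that add atoms: none
Why: Aldol addition of the dianion of an ortho-hydroxyacetophenone (phenoxide plus kinetic methyl ketone enolate) to a non-enolisable aldehyde forms C2–C3, the cold acidic quench limits retro-aldol, dehydration and silyl migration, and the carbinol centre is formed as the racemate.

**Step 7**
Reactants: 11 the racemic aldol adduct
Product: 12 rac-5,4'-bis(2-methylbut-3-en-2-yloxy)-7,2'-bis(triisopropylsilyloxy)flavanone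
Conditions: PPh3, DIAD, THF, 0 °C → rt
Reagents that add atoms: none
Why: In this intramolecular Mitsunobu etherification the ketone-chelated phenol displaces the activated benzylic hydroxyl in a 6-exo-tet closure that forms O1–C2 under neutral conditions below the rearrangement temperature; as the centre is still racemic, any ionisation at the electron-rich benzylic carbon is harmless.

**Step 8**
Reactants: 12 rac-5,4'-bis(2-methylbut-3-en-2-yloxy)-7,2'-bis(triisopropylsilyloxy)flavanone
Product: 13 (2S)-5,4'-bis(2-methylbut-3-en-2-yloxy)-7,2'-bis(triisopropylsilyloxy)flavanone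
Conditions: RuCl(p-cymene)[(R,R)-TsDPEN] (1 mol%), HCO2H/Et3N (1:1), EtOAc, rt, stopped slightly beyond half conversion; chromatography
Reagents that add atoms: none
Why: In this kinetic resolution by asymmetric transfer hydrogenation the catalyst should reduce the C4 ketone of the (2R) enantiomer to the cis-flavan-4-ol much faster than that of the mismatched (2S) ketone, which is recovered and separated from the alcohol, while terminal alkenes, silyl ethers and tertiary ethers are inert to this outer-sphere hydride transfer.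

**Step 9**
Reactants: 13 (2S)-5,4'-bis(2-methylbut-3-en-2-yloxy)-7,2'-bis(triisopropylsilyloxy)flavanone
Product: 15 (2S)-5,4'-dihydroxy-6,5'-bis(3-methylbut-2-enyl)-7,2'-bis(triisopropylsilyloxy)flavanone, via ring A rearranged mono-ether 14 (not isolated)
Conditions: degassed PhMe, 110 °C, sealed tube
Reagents that add atoms: none
Why: Each tertiary allyl aryl ether undergoes a concerted suprafacial [3,3]-sigmatropic shift through a chair-like six-membered transition state in which the O–C(CH3)2 bond breaks as the terminal CH2 bonds to the ortho carbon (C6 on ring A, C5' on ring B), and the resulting cyclohexadienones enolise to the 5- and 4'-phenols, so each 1,1-dimethylallyl ether emerges as a normal 3,3-dimethylallyl group. The closest known reaction type is the aromatic Claisen rearrangement of aryl 1,1-dimethylallyl ethers to ortho-prenylphenols, here run twice in one molecule with 14 as the expected half-way stage. No ring is closed and no stereocentre is created; C2 is a spectator and should keep its S configuration because the medium is neutral, aprotic and free of base. On ring A there is no regiochemical choice, since O5 has only C6 as a free ortho position and the C6 dienone should tautomerise faster than it could relay the allyl group to C8. On ring B the required preference for C5' over C3' should come from the bulky 2'-O-TIPS group flanking C3' and from the general tendency of allyl aryl ethers with a meta donor to rearrange to the position para to that donor. Tertiary ethers of this kind rearrange near 110 °C, well below the temperature needed for primary allyl ethers, which limits thermal stress on the silyl ethers and on C2.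

**Step 10**
Reactants: 15 (2S)-5,4'-dihydroxy-6,5'-bis(3-methylbut-2-enyl)-7,2'-bis(triisopropylsilyloxy)flavanone
Product: 16 (2S)-5,7,2',4'-tetrahydroxy-6,5'-bis(3-methylbut-2-enyl)flavanone (CNP0320454.1)
Conditions: Bu4NF (TBAF)/AcOH (1:1, 2.5 equiv), THF, 0 °C
Reagents that add atoms: none
Why: Fluoride-induced cleavage of the two aryl silyl ethers is buffered by acetic acid so that free phenoxides, and with them retro-oxa-Michael opening at O1–C2 and epimerisation of C2, are suppressed, while the absence of strong acid keeps the ortho-prenylphenols from cyclising to chromans.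

**Compound list**

1 | 2-methylbut-3-en-2-ol | CC(C)(O)C=C | starting material
2 | lithium 2-methylbut-3-en-2-olate | [Li+].[O-]C(C)(C)C=C | intermediate
3 | tert-butyl 2-methylbut-3-en-2-yl carbonate | CC(C)(C)OC(=O)OC(C)(C)C=C | intermediate
4 | 2,4,6-trihydroxyacetophenone | CC(=O)c1c(O)cc(O)cc1O | starting material
5 | 1-[2,6-dihydroxy-4-(triisopropylsilyloxy)phenyl]ethan-1-one | CC(=O)c1c(O)cc(O[Si](C(C)C)(C(C)C)C(C)C)cc1O | intermediate
6 | 1-[2-hydroxy-6-(2-methylbut-3-en-2-yloxy)-4-(triisopropylsilyloxy)phenyl]ethan-1-one | CC(=O)c1c(O)cc(O[Si](C(C)C)(C(C)C)C(C)C)cc1OC(C)(C)C=C | intermediate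
7 | 2,4-dihydroxybenzaldehyde | O=Cc1ccc(O)cc1O | starting material
8 | 2-hydroxy-4-(2-methylbut-3-en-2-yloxy)benzaldehyde | O=Cc1ccc(OC(C)(C)C=C)cc1O | intermediate
9 | 4-(2-methylbut-3-en-2-yloxy)-2-(triisopropylsilyloxy)benzaldehyde | O=Cc1ccc(OC(C)(C)C=C)cc1O[Si](C(C)C)(C(C)C)C(C)C | intermediate
10 | dilithium enolate phenoxide of 6 | [Li+].[Li+].C=C([O-])c1c([O-])cc(O[Si](C(C)C)(C(C)C)C(C)C)cc1OC(C)(C)C=C | intermediate
11 | rac-3-hydroxy-1-[2-hydroxy-6-(2-methylbut-3-en-2-yloxy)-4-(triisopropylsilyloxy)phenyl]-3-[4-(2-methylbut-3-en-2-yloxy)-2-(triisopropylsilyloxy)phenyl]propan-1-one | OC(CC(=O)c1c(O)cc(O[Si](C(C)C)(C(C)C)C(C)C)cc1OC(C)(C)C=C)c1ccc(OC(C)(C)C=C)cc1O[Si](C(C)C)(C(C)C)C(C)C | intermediate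
12 | rac-5,4'-bis(2-methylbut-3-en-2-yloxy)-7,2'-bis(triisopropylsilyloxy)flavanone | C=CC(C)(C)Oc1ccc(C2CC(=O)c3c(cc(O[Si](C(C)C)(C(C)C)C(C)C)cc3OC(C)(C)C=C)O2)c(O[Si](C(C)C)(C(C)C)C(C)C)c1 | intermediate
13 | (2S)-5,4'-bis(2-methylbut-3-en-2-yloxy)-7,2'-bis(triisopropylsilyloxy)flavanone | C=CC(C)(C)Oc1ccc([C@@H]2CC(=O)c3c(cc(O[Si](C(C)C)(C(C)C)C(C)C)cc3OC(C)(C)C=C)O2)c(O[Si](C(C)C)(C(C)C)C(C)C)c1 | intermediate
14 | (2S)-5-hydroxy-6-(3-methylbut-2-enyl)-4'-(2-methylbut-3-en-2-yloxy)-7,2'-bis(triisopropylsilyloxy)flavanone | C=CC(C)(C)Oc1ccc([C@@H]2CC(=O)c3c(cc(O[Si](C(C)C)(C(C)C)C(C)C)c(CC=C(C)C)c3O)O2)c(O[Si](C(C)C)(C(C)C)C(C)C)c1 | intermediate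
15 | (2S)-5,4'-dihydroxy-6,5'-bis(3-methylbut-2-enyl)-7,2'-bis(triisopropylsilyloxy)flavanone | CC(C)=CCc1cc([C@@H]2CC(=O)c3c(cc(O[Si](C(C)C)(C(C)C)C(C)C)c(CC=C(C)C)c3O)O2)c(O[Si](C(C)C)(C(C)C)C(C)C)cc1O | intermediate
16 | (2S)-5,7,2',4'-tetrahydroxy-6,5'-bis(3-methylbut-2-enyl)flavanone | CC(C)=CCc1cc([C@@H]2CC(=O)c3c(cc(O)c(CC=C(C)C)c3O)O2)c(O)cc1O | target

**Step count and risks**

Total steps: 10. Longest linear sequence: 8 steps (1 → 3 → 8 → 9 → 11 → 12 → 13 → 15 → 16, steps 1, 4, 5, 6, 7, 8, 9, 10).

Steps most likely to fail: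

1. Step 3. The phenoxide of the electron-rich, chelated ring may be allylated on carbon instead of oxygen, may attack the primary allyl terminus to give the linear prenyl ether, or may be etherified twice. Fallback, from 5 back to 6: copper-catalysed O-propargylation with 3-chloro-3-methylbut-1-yne (CuCl2·2H2O cat., DBU, MeCN, 0 °C) would give 1-[2-hydroxy-6-(2-methylbut-3-yn-2-yloxy)-4-(triisopropylsilyloxy)phenyl]ethan-1-one F1. Semihydrogenation (H2, Pd on CaCO3 poisoned with Pb(OAc)2, quinoline, EtOAc) would then give 6. This route has no allyl-palladium intermediate, so neither the linear ether nor palladium-mediated C-allylation can arise.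

2. Step 9. Attack at C3' may compete on ring B and give the 3'-prenyl isomer, or the crowded O5 ether may fragment with loss of the allyl unit instead of rearranging. Fallback, from 9 back to 16: the ring B rearrangement would be run alone on the aldehyde (PhMe, 110 °C), where regioisomers separate easily and no stereocentre is at risk, to give 4-hydroxy-5-(3-methylbut-2-enyl)-2-(triisopropylsilyloxy)benzaldehyde F2. Silylation (TIPSCl, imidazole, DMF) would give 5-(3-methylbut-2-enyl)-2,4-bis(triisopropylsilyloxy)benzaldehyde F3. Addition of dianion 10 would give the racemic aldol adduct F4, Mitsunobu closure (PPh3, DIAD) the racemic 5'-prenyl flavanone F5, and the transfer-hydrogenation resolution of step 8 the (2S)-5'-prenyl flavanone F6. A single Claisen rearrangement on ring A (PhMe, 110 °C), where only C6 is open, would give the (2S)-6,5'-diprenyl tris-silyl ether F7. Bu4NF/AcOH would cleave all three silyl ethers and rejoin the route at 16.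

3. Step 8. The rate difference between the enantiomers may be too small, for example because the peri O5 substituent slows hydride transfer to C4, so that the recovered ketone is not enantiopure. Fallback, from 6 back to 13, replacing resolution by enantioselective C2–C3 bond formation and invertive ring closure: TMSOTf/Et3N (CH2Cl2, 0 °C) would convert 6 into trimethyl{1-[2-(2-methylbut-3-en-2-yloxy)-4-(triisopropylsilyloxy)-6-(trimethylsilyloxy)phenyl]vinyloxy}silane F8. An enantioselective Mukaiyama aldol addition to 9 would follow, catalysed by the B-butyl oxazaborolidinone prepared from N-tosyltryptophan and BuB(OH)2 (antipode chosen to give the R carbinol; EtCN, −78 °C). Mild hydrolysis of the trimethylsilyl ethers would give (3R)-3-hydroxy-1-[2-hydroxy-6-(2-methylbut-3-en-2-yloxy)-4-(triisopropylsilyloxy)phenyl]-3-[4-(2-methylbut-3-en-2-yloxy)-2-(triisopropylsilyloxy)phenyl]propan-1-one F9. Mitsunobu closure (PPh3, DIAD, THF, −20 °C) with inversion at the benzylic carbon would return to the route at 13.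

**Further compounds**

F1 | step 3 | 1-[2-hydroxy-6-(2-methylbut-3-yn-2-yloxy)-4-(triisopropylsilyloxy)phenyl]ethan-1-one | CC(=O)c1c(O)cc(O[Si](C(C)C)(C(C)C)C(C)C)cc1OC(C)(C)C#C
F2 | step 9 | 4-hydroxy-5-(3-methylbut-2-enyl)-2-(triisopropylsilyloxy)benzaldehyde | O=Cc1cc(CC=C(C)C)c(O)cc1O[Si](C(C)C)(C(C)C)C(C)C
F3 | step 9 | 5-(3-methylbut-2-enyl)-2,4-bis(triisopropylsilyloxy)benzaldehyde | O=Cc1cc(CC=C(C)C)c(O[Si](C(C)C)(C(C)C)C(C)C)cc1O[Si](C(C)C)(C(C)C)C(C)C
F4 | step 9 | rac-3-hydroxy-1-[2-hydroxy-6-(2-methylbut-3-en-2-yloxy)-4-(triisopropylsilyloxy)phenyl]-3-[5-(3-methylbut-2-enyl)-2,4-bis(triisopropylsilyloxy)phenyl]propan-1-one | OC(CC(=O)c1c(O)cc(O[Si](C(C)C)(C(C)C)C(C)C)cc1OC(C)(C)C=C)c1cc(CC=C(C)C)c(O[Si](C(C)C)(C(C)C)C(C)C)cc1O[Si](C(C)C)(C(C)C)C(C)C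
F5 | step 9 | rac-5-(2-methylbut-3-en-2-yloxy)-5'-(3-methylbut-2-enyl)-7,2',4'-tris(triisopropylsilyloxy)flavanone | CC(C)=CCc1cc(C2CC(=O)c3c(cc(O[Si](C(C)C)(C(C)C)C(C)C)cc3OC(C)(C)C=C)O2)c(O[Si](C(C)C)(C(C)C)C(C)C)cc1O[Si](C(C)C)(C(C)C)C(C)C
F6 | step 9 | (2S)-5-(2-methylbut-3-en-2-yloxy)-5'-(3-methylbut-2-enyl)-7,2',4'-tris(triisopropylsilyloxy)flavanone | CC(C)=CCc1cc([C@@H]2CC(=O)c3c(cc(O[Si](C(C)C)(C(C)C)C(C)C)cc3OC(C)(C)C=C)O2)c(O[Si](C(C)C)(C(C)C)C(C)C)cc1O[Si](C(C)C)(C(C)C)C(C)C
F7 | step 9 | (2S)-5-hydroxy-6,5'-bis(3-methylbut-2-enyl)-7,2',4'-tris(triisopropylsilyloxy)flavanone | CC(C)=CCc1cc([C@@H]2CC(=O)c3c(cc(O[Si](C(C)C)(C(C)C)C(C)C)c(CC=C(C)C)c3O)O2)c(O[Si](C(C)C)(C(C)C)C(C)C)cc1O[Si](C(C)C)(C(C)C)C(C)C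
F8 | step 8 | trimethyl{1-[2-(2-methylbut-3-en-2-yloxy)-4-(triisopropylsilyloxy)-6-(trimethylsilyloxy)phenyl]vinyloxy}silane | C=C(O[Si](C)(C)C)c1c(O[Si](C)(C)C)cc(O[Si](C(C)C)(C(C)C)C(C)C)cc1OC(C)(C)C=C
F9 | step 8 | (3R)-3-hydroxy-1-[2-hydroxy-6-(2-methylbut-3-en-2-yloxy)-4-(triisopropylsilyloxy)phenyl]-3-[4-(2-methylbut-3-en-2-yloxy)-2-(triisopropylsilyloxy)phenyl]propan-1-one | O[C@H](CC(=O)c1c(O)cc(O[Si](C(C)C)(C(C)C)C(C)C)cc1OC(C)(C)C=C)c1ccc(OC(C)(C)C=C)cc1O[Si](C(C)C)(C(C)C)C(C)C
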